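Everything rests on cutting the bond between C3 of the inner dihydrofuran and the resorcinol ring (ring C) of the seven-membered carbocycle. The feature exploited is this ring-fusion carbon. Its aryl substituent sits trans to the C2 aryl group, the pattern left when aryl and hydrogen add to the same face of C2=C3 in a 2-arylbenzofuran. One palladium-catalysed reductive Heck closure thus forms the C3–aryl bond, closes the cycloheptadiene, dearomatises the furan and sets C2 and C3. The precursor is a 2-(4-methoxyphenyl)benzofuran with a pivalate at C6 and, at C4, an (S)-2,2-diarylethyl arm that ends in an aryl triflate. The outer dihydrofuran follows by carbene C–H insertion.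

Key step: step 10

Labels:
- Benzofuran numbering is kept for ring A and the inner furan or dihydrofuran (O1, C2, C3, C3a, C4–C7, C7a).
- Ring B is the 4-oxygenated phenyl group on C2.
- Ring C is the dioxygenated benzene ring of the seven-membered carbocycle (C1'' bonded to C3, C2'' bonded to the methine, oxygen on C3'' and C5'').
- The methine is the CH that joins C2'', ring D (2,4-dioxygenated phenyl) and the CH2 group on C4.
- C2' and C3' belong to the outer dihydrofuran (its oxygen on C6, C3' on C5), with ring F (4-oxygenated phenyl) on C2' and ring E (3,5-dioxygenated phenyl) on C3'.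
- The target is 2S,3S; methine S; 2'R,3'R.

Which antipode of the dirhodium catalyst leads to 3'R cannot be deduced safely for a di-ortho-substituted diaryl carbene. Both mirror images of Rh2(PTAD)4 are commercial, and the one to use is chosen by a trial run.

Step 1
Reactants: 1 5,7-dimethoxycoumarin; 2 2,4-dimethoxyphenylboronic acid
Product: 3 (S)-4-(2,4-dimethoxyphenyl)-5,7-dimethoxychroman-2-one
Conditions: Rh(acac)(C2H4)2 (3 mol %), (S)-Segphos (3.3 mol %), 2 (4 equiv, in portions), dioxane/H2O 10:1, 60 °C
Reagents that add atoms: none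
Why: Hayashi–Miyaura asymmetric 1,4-addition, in which the aryl–rhodium species held by (S)-Segphos adds to one face of C4 and hydrolysis of the rhodium enolate releases the lactone; since (R)-Segphos is known to give (R)-4-arylchroman-2-ones with the same priority order (C4a > new aryl > C3 > H), the S ligand should set the diarylmethine as S.

Step 2
Reactants: 3 (S)-4-(2,4-dimethoxyphenyl)-5,7-dimethoxychroman-2-one
Product: 6 (S)-3-[2-(benzyloxy)-4,6-dimethoxyphenyl]-3-(2,4-dimethoxyphenyl)propanoic acid, via ring-opened phenol methyl ester 4 (not isolated), via benzyl ether methyl ester 5 (not isolated)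
Conditions: BnBr, K2CO3, MeOH, 60 °C; then aq NaOH, 60 °C; then 1 M HCl to pH 2
Reagents that add atoms: benzyl bromide, BrCc1ccccc1; water (from aq NaOH), O
Why: Carbonate-promoted methanolysis opens the aryl lactone, Williamson benzylation caps the freed phenoxide before it can relactonise and saponification in the same flask gives the acid, all without touching the stereocentre, which is beta to the carbonyl group and not enolisable.

Step 3
Reactants: 6 (S)-3-[2-(benzyloxy)-4,6-dimethoxyphenyl]-3-(2,4-dimethoxyphenyl)propanoic acid
Product: 8 (S)-1-(benzyloxy)-2-[1-(2,4-dimethoxyphenyl)-2-iodoethyl]-3,5-dimethoxybenzene, via Barton ester 7 (not isolated)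
Conditions: N-hydroxypyridine-2-thione, DCC, CH2Cl2, 0 °C, dark; then CHI3, hv (tungsten lamp), rt
Reagents that add atoms: iodoform, IC(I)I
Why: Barton decarboxylative iodination, chosen because iodine-atom transfer from CHI3 traps the primary 2,2-diarylethyl radical far faster than its 1,2-aryl (neophyl-type) shift or hydrogen abstraction from the benzyl ether can occur, so that the constitution and the S centre (not a radical site) should be kept.

Step 4
Reactants: 9 5-bromoresorcinol
Product: 10 5-bromo-4-iodobenzene-1,3-diol
Conditions: NIS (1.0 equiv), MeCN, 0 °C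
Reagents that add atoms: N-iodosuccinimide, O=C1CCC(=O)N1I
Why: Electrophilic aromatic iodination, in which resorcinols in a non-aqueous medium react para to one hydroxyl group, here at C4 next to bromine, rather than at C2 between the hydroxyl groups, while one equivalent of reagent at low temperature limits double iodination.

Step 5
Reactants: 10 5-bromo-4-iodobenzene-1,3-diol; 11 4-ethynylanisole
Product: 13 4-bromo-2-(4-methoxyphenyl)benzofuran-6-ol, via alkynylresorcinol 12 (not isolated)
Conditions: PdCl2(PPh3)2 (3 mol %), CuI (5 mol %), Et3N, DMF, rt then 60 °C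
Reagents that add atoms: none
Why: Sonogashira coupling at the C–I bond, which undergoes oxidative addition much faster than C–Br, followed by copper- and base-assisted 5-endo-dig hydroalkoxylation by the only hydroxyl group ortho to the alkyne, which places bromine at C4 and the free hydroxyl group at C6 without any protecting group.

Step 6
Reactants: 13 4-bromo-2-(4-methoxyphenyl)benzofuran-6-ol
Product: 14 4-bromo-2-(4-methoxyphenyl)benzofuran-6-yl pivalate
Conditions: PivCl, Et3N, DMAP (cat.), CH2Cl2, 0 °C to rt
Reagents that add atoms: pivaloyl chloride, CC(C)(C)C(=O)Cl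
Why: DMAP-catalysed acylation of the phenol; the pivalate is chosen because it tolerates organozinc reagents, hydrogenolysis, triflation and hot formate and leaves later by mild methanolysis, so that the benzylic C2–O bond made in the key step never meets hydrogen over palladium.

Step 7
Reactants: 8 (S)-1-(benzyloxy)-2-[1-(2,4-dimethoxyphenyl)-2-iodoethyl]-3,5-dimethoxybenzene; 14 4-bromo-2-(4-methoxyphenyl)benzofuran-6-yl pivalate
Product: 16 4-{(S)-2-[2-(benzyloxy)-4,6-dimethoxyphenyl]-2-(2,4-dimethoxyphenyl)ethyl}-2-(4-methoxyphenyl)benzofuran-6-yl pivalate, via alkylzinc iodide 15 (not isolated)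
Conditions: 8, Zn dust, LiCl, THF, 25–35 °C; then 14, Pd(OAc)2 (3 mol %), SPhos (6 mol %), THF, 45 °C
Reagents that add atoms: none
Why: LiCl-promoted zinc insertion and Negishi sp3–sp2 cross-coupling, in which the C–C bond is made by two-electron transmetalation and by a reductive elimination that SPhos accelerates over beta-hydride elimination, the ester survives the mild organozinc reagent and the stereocentre next to the reacting carbon is not involved.

Step 8
Reactants: 16 4-{(S)-2-[2-(benzyloxy)-4,6-dimethoxyphenyl]-2-(2,4-dimethoxyphenyl)ethyl}-2-(4-methoxyphenyl)benzofuran-6-yl pivalate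
Product: 17 4-[(S)-2-(2,4-dimethoxyphenyl)-2-(2-hydroxy-4,6-dimethoxyphenyl)ethyl]-2-(4-methoxyphenyl)benzofuran-6-yl pivalate
Conditions: H2 (1 atm), Pd/C, EtOAc/EtOH, rt
Reagents that add atoms: none
Why: Catalytic hydrogenolysis of the aryl benzyl ether, which at one atmosphere is much faster than saturation of the 2-arylbenzofuran double bond and leaves the pivalate and the methyl ethers alone.

Step 9
Reactants: 17 4-[(S)-2-(2,4-dimethoxyphenyl)-2-(2-hydroxy-4,6-dimethoxyphenyl)ethyl]-2-(4-methoxyphenyl)benzofuran-6-yl pivalate
Product: 18 4-{(S)-2-(2,4-dimethoxyphenyl)-2-[2,4-dimethoxy-6-(triflyloxy)phenyl]ethyl}-2-(4-methoxyphenyl)benzofuran-6-yl pivalate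
Conditions: Tf2O, pyridine, CH2Cl2, 0 °C
Reagents that add atoms: triflic anhydride, O=S(=O)(OS(=O)(=O)C(F)(F)F)C(F)(F)F
Why: O-Sulfonylation of the only free phenol, a standard aryl triflate synthesis that works for ortho-branched phenols and does not affect the electron-rich rings at 0 °C.

Step 10
Reactants: 18 4-{(S)-2-(2,4-dimethoxyphenyl)-2-[2,4-dimethoxy-6-(triflyloxy)phenyl]ethyl}-2-(4-methoxyphenyl)benzofuran-6-yl pivalate
Product: 19 tetracyclic core pivalate (2S,3S-trans inner dihydrofuran; methine S; C3 bonded to C1'' of ring C; pivalate on C6)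
Conditions: Pd2(dba)3 (5 mol %), dppf (12 mol %), HCO2Na (1.5 equiv, finely ground), 4 Å MS, DMF (0.02 M), 90 °C
Reagents that add atoms: none
Why: Proposed new method: zerovalent palladium carrying dppf inserts into the C–OTf bond of 18 and, since triflate does not bind, the cationic arylpalladium species can take up the furan C2=C3 bond before the sparingly soluble formate arrives; suprafacial migratory insertion joins C1'' of ring C to C3 and leaves the metal on C2 as a benzylic species stabilised by ring B, after which formate binds, loses CO2 and C–H reductive elimination with retention puts hydrogen on the face that received the aryl group, so rings B and C end trans. The closest known reaction type is the intramolecular dearomative reductive Heck reaction of indoles and benzofurans, shown so far only for five- and six-membered closures. The one new ring, the cycloheptadiene, closes in the 7-exo-trig mode, because the two-carbon tether on C4 lets the aryl carbon reach C3 whereas attack at C2 would be an 8-endo process. C3 is controlled by the S methine: allylic 1,3-strain with the flanking methoxy group of ring C holds the methine C–H near the plane of that ring, ring D therefore stands pseudo-axial on one face of the forming ring and C2 with ring B and the metal is pushed to the other face, which leaves H3 trans to the methine hydrogen, and C2 is controlled by C3 through the syn addition. Return to the aromatic furan by beta-hydride elimination is hindered because H3 lies anti to palladium. The step needs insertion to outrun formate reduction of the arylpalladium species and C–H palladation of ring D, which the non-coordinating leaving group, the chelating ligand, the absence of acetate or carbonate and the ortho-branched methine that holds the benzofuran over the metal are meant to secure.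

Step 11
Reactants: 19 tetracyclic core pivalate
Product: 20 tetracyclic core phenol (free C6–OH; 2S,3S; methine S)
Conditions: K2CO3, MeOH/THF, rt
Reagents that add atoms: none
Why: Base-catalysed transesterification (methanolysis) of the aryl pivalate, mild enough to leave all ethers and the three stereocentres, none of which carries an acidic hydrogen under these conditions, intact.

Step 12
Reactants: 20 tetracyclic core phenol; 21 paraformaldehyde
Product: 22 core salicylaldehyde (CHO on C5 between C6–OH and C4–CH2; 2S,3S; methine S)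
Conditions: MgCl2 (anhydrous), Et3N, 21, MeCN, reflux; then 1 M HCl
Reagents that add atoms: none
Why: Casnati–Skattebøl ortho-formylation runs through the magnesium phenoxide, so only ring A, the sole free phenol among five electron-rich rings, reacts, and of its two ortho carbons C5, para to O1, is the more nucleophilic one, as in the formylation of 3-alkoxy-5-alkylphenols, whereas C7 between the two oxygens is avoided.

Step 13
Reactants: 22 core salicylaldehyde; 23 4-methoxybenzyl chloride
Product: 24 core aldehyde 4-methoxybenzyl ether (C6–O–CH2–ring F; CHO on C5)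
Conditions: 23, K2CO3, NaI (cat.), DMF, 50 °C
Reagents that add atoms: none
Why: Williamson ether synthesis on the chelated phenol under iodide catalysis installs the CH2 group and ring F that become C2' and its aryl substituent.

Step 14
Reactants: 24 core aldehyde 4-methoxybenzyl ether; 25 1-bromo-3,5-dimethoxybenzene
Product: 27 core diarylcarbinol (C5–CH(OH)–ring E; both carbinol epimers), via 3,5-dimethoxyphenylmagnesium bromide 26 (not isolated)
Conditions: 25, Mg, THF, reflux; then 24, THF, 0 °C; then H2O
Reagents that add atoms: none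
Why: Grignard 1,2-addition to the aldehyde brings in ring E, and the carbinol centre forms without control, which is harmless because the next step destroys it.

Step 15
Reactants: 27 core diarylcarbinol
Product: 28 core diaryl ketone (C5–C(=O)–ring E; C6–O–CH2–ring F)
Conditions: Dess–Martin periodinane, NaHCO3, CH2Cl2, 0 °C to rt
Reagents that add atoms: none
Why: Dess–Martin oxidation of the doubly benzylic alcohol under bicarbonate buffering, which avoids acid ionisation of the electron-rich benzhydrol and does not attack the aryl ethers or the dihydrofuran.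

Step 16
Reactants: 28 core diaryl ketone
Product: 29 hydrazone of 28 (C=N–NH2; E/Z mixture)
Conditions: N2H4·H2O (30 equiv), AcOH (1 equiv), n-BuOH, 120 °C, sealed tube
Reagents that add atoms: hydrazine (as hydrate), NN
Why: Acid-catalysed hydrazone condensation, driven by a large excess of the small nucleophile and by heat because the carbonyl group is flanked by two ortho substituents, and run without strong base so that no Wolff–Kishner reduction sets in.

Step 17
Reactants: 29 hydrazone of 28
Product: 31 cis-outer-ring octamethyl ether (2S,3S; methine S; 2'S,3'R), via diaryldiazomethane 30 (not isolated)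
Conditions: MnO2 (10 equiv), CH2Cl2, rt, filtration through Celite; then slow addition to Rh2(PTAD)4 (1 mol %, the one enantiomer that leads to 3'R), CH2Cl2, 0 °C
Reagents that add atoms: none
Why: Dehydrogenation of the hydrazone by MnO2 gives the diaryldiazomethane, whose donor/donor rhodium carbene inserts into the neighbouring O–CH2–aryl C–H bond (intramolecular 1,5 C–H insertion), a reaction known to give cis-2,3-diaryl-2,3-dihydrobenzofurans whose absolute configuration is dictated by the chiral dirhodium tetracarboxylate, so that C3' is set as R and C2' for the time being as S.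

Step 18
Reactants: 31 cis-outer-ring octamethyl ether
Product: 32 octamethyl ether of the target (2S,3S; methine S; 2'R,3'R; both dihydrofurans trans)
Conditions: TFA (10 equiv), CH2Cl2, 0 °C to rt
Reagents that add atoms: none
Why: Acid-catalysed epimerisation, in which reversible heterolysis of the C2'–O bond to the 4-methoxybenzylic cation and re-closure lead to the more stable trans isomer, so that C2' changes from S to R while C3' and the methine are untouched and the inner dihydrofuran, already trans, can only return to itself.

Step 19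
Reactants: 32 octamethyl ether of the target
Product: 33 CNP0154047.3 (target)
Conditions: BBr3 (24 equiv), CH2Cl2, −78 °C to rt; then H2O, 0 °C
Reagents that add atoms: none
Why: Lewis-acid ether cleavage, in which BBr3 binds each of the eight methoxy oxygens and bromide removes the methyl group by SN2 attack, while no bond to a stereocentre is broken for good and both dihydrofurans are already in their stable trans form.

Compound list
1 | 5,7-dimethoxycoumarin | COc1cc(OC)c2ccc(=O)oc2c1 | starting material
2 | 2,4-dimethoxyphenylboronic acid | COc1ccc(B(O)O)c(OC)c1 | starting material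
3 | (S)-4-(2,4-dimethoxyphenyl)-5,7-dimethoxychroman-2-one | O=C1C[C@@H](c2ccc(OC)cc2OC)c2c(OC)cc(OC)cc2O1 | intermediate
4 | methyl (S)-3-(2,4-dimethoxyphenyl)-3-(2-hydroxy-4,6-dimethoxyphenyl)propanoate (ring-opened phenol methyl ester) | COC(=O)C[C@@H](c1ccc(OC)cc1OC)c1c(OC)cc(OC)cc1O | intermediate
5 | methyl (S)-3-[2-(benzyloxy)-4,6-dimethoxyphenyl]-3-(2,4-dimethoxyphenyl)propanoate (benzyl ether methyl ester) | COC(=O)C[C@@H](c1ccc(OC)cc1OC)c1c(OC)cc(OC)cc1OCc1ccccc1 | intermediate
6 | (S)-3-[2-(benzyloxy)-4,6-dimethoxyphenyl]-3-(2,4-dimethoxyphenyl)propanoic acid | OC(=O)C[C@@H](c1ccc(OC)cc1OC)c1c(OC)cc(OC)cc1OCc1ccccc1 | intermediate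
7 | Barton ester of 6 (2-thioxopyridin-1(2H)-yl ester, S) | O=C(ON1C=CC=CC1=S)C[C@@H](c1ccc(OC)cc1OC)c1c(OC)cc(OC)cc1OCc1ccccc1 | intermediate
8 | (S)-1-(benzyloxy)-2-[1-(2,4-dimethoxyphenyl)-2-iodoethyl]-3,5-dimethoxybenzene | IC[C@@H](c1ccc(OC)cc1OC)c1c(OC)cc(OC)cc1OCc1ccccc1 | intermediate
9 | 5-bromoresorcinol | Oc1cc(O)cc(Br)c1 | starting material
10 | 5-bromo-4-iodobenzene-1,3-diol | Oc1cc(O)c(I)c(Br)c1 | intermediate
11 | 4-ethynylanisole | COc1ccc(C#C)cc1 | starting material
12 | 5-bromo-4-[(4-methoxyphenyl)ethynyl]benzene-1,3-diol (alkynylresorcinol) | COc1ccc(C#Cc2c(O)cc(O)cc2Br)cc1 | intermediate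
13 | 4-bromo-2-(4-methoxyphenyl)benzofuran-6-ol | COc1ccc(-c2cc3c(Br)cc(O)cc3o2)cc1 | intermediate
14 | 4-bromo-2-(4-methoxyphenyl)benzofuran-6-yl pivalate | COc1ccc(-c2cc3c(Br)cc(OC(=O)C(C)(C)C)cc3o2)cc1 | intermediate
15 | (S)-2-[2-(benzyloxy)-4,6-dimethoxyphenyl]-2-(2,4-dimethoxyphenyl)ethylzinc iodide | I[Zn]C[C@@H](c1ccc(OC)cc1OC)c1c(OC)cc(OC)cc1OCc1ccccc1 | intermediate
16 | 4-{(S)-2-[2-(benzyloxy)-4,6-dimethoxyphenyl]-2-(2,4-dimethoxyphenyl)ethyl}-2-(4-methoxyphenyl)benzofuran-6-yl pivalate | COc1ccc(-c2cc3c(C[C@@H](c4ccc(OC)cc4OC)c4c(OC)cc(OC)cc4OCc4ccccc4)cc(OC(=O)C(C)(C)C)cc3o2)cc1 | intermediate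
17 | 4-[(S)-2-(2,4-dimethoxyphenyl)-2-(2-hydroxy-4,6-dimethoxyphenyl)ethyl]-2-(4-methoxyphenyl)benzofuran-6-yl pivalate | COc1ccc(-c2cc3c(C[C@@H](c4ccc(OC)cc4OC)c4c(OC)cc(OC)cc4O)cc(OC(=O)C(C)(C)C)cc3o2)cc1 | intermediate
18 | 4-{(S)-2-(2,4-dimethoxyphenyl)-2-[2,4-dimethoxy-6-(triflyloxy)phenyl]ethyl}-2-(4-methoxyphenyl)benzofuran-6-yl pivalate (key-step precursor) | COc1ccc(-c2cc3c(C[C@@H](c4ccc(OC)cc4OC)c4c(OC)cc(OC)cc4OS(=O)(=O)C(F)(F)F)cc(OC(=O)C(C)(C)C)cc3o2)cc1 | intermediate
19 | tetracyclic core pivalate: (2S,3S)-trans-2-(4-methoxyphenyl)-2,3-dihydrobenzofuran-6-yl pivalate with C3 bonded to C1'' of ring C (3'',5''-dimethoxy) and C4–CH2 bonded to the (S)-methine on C2'' that bears ring D (2,4-dimethoxyphenyl); H3 trans to the methine H | COc1ccc([C@H]2Oc3cc(OC(=O)C(C)(C)C)cc4c3[C@@H]2c2cc(OC)cc(OC)c2[C@H](c2ccc(OC)cc2OC)C4)cc1 | intermediate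
20 | tetracyclic core phenol: as 19 with free C6–OH | COc1ccc([C@H]2Oc3cc(O)cc4c3[C@@H]2c2cc(OC)cc(OC)c2[C@H](c2ccc(OC)cc2OC)C4)cc1 | intermediate
21 | paraformaldehyde (written as formaldehyde) | C=O | starting material
22 | core salicylaldehyde: as 20 with CHO on C5 | COc1ccc([C@H]2Oc3cc(O)c(C=O)c4c3[C@@H]2c2cc(OC)cc(OC)c2[C@H](c2ccc(OC)cc2OC)C4)cc1 | intermediate
23 | 4-methoxybenzyl chloride | COc1ccc(CCl)cc1 | starting material
24 | core aldehyde 4-methoxybenzyl ether: as 22 with C6–O–CH2–C6H4-4-OMe | COc1ccc([C@H]2Oc3cc(OCc5ccc(OC)cc5)c(C=O)c4c3[C@@H]2c2cc(OC)cc(OC)c2[C@H](c2ccc(OC)cc2OC)C4)cc1 | intermediate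
25 | 1-bromo-3,5-dimethoxybenzene | COc1cc(Br)cc(OC)c1 | starting material
26 | 3,5-dimethoxyphenylmagnesium bromide | COc1cc([Mg]Br)cc(OC)c1 | intermediate
27 | core diarylcarbinol: as 24 with C5–CH(OH)(3,5-dimethoxyphenyl), both carbinol epimers | COc1ccc([C@H]2Oc3cc(OCc5ccc(OC)cc5)c(C(O)c5cc(OC)cc(OC)c5)c4c3[C@@H]2c2cc(OC)cc(OC)c2[C@H](c2ccc(OC)cc2OC)C4)cc1 | intermediate
28 | core diaryl ketone: as 24 with C5–C(=O)(3,5-dimethoxyphenyl) | COc1ccc([C@H]2Oc3cc(OCc5ccc(OC)cc5)c(C(=O)c5cc(OC)cc(OC)c5)c4c3[C@@H]2c2cc(OC)cc(OC)c2[C@H](c2ccc(OC)cc2OC)C4)cc1 | intermediate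
29 | hydrazone of 28 (E/Z mixture) | COc1ccc([C@H]2Oc3cc(OCc5ccc(OC)cc5)c(C(=NN)c5cc(OC)cc(OC)c5)c4c3[C@@H]2c2cc(OC)cc(OC)c2[C@H](c2ccc(OC)cc2OC)C4)cc1 | intermediate
30 | diaryldiazomethane from 29 | COc1ccc([C@H]2Oc3cc(OCc5ccc(OC)cc5)c(C(=[N+]=[N-])c5cc(OC)cc(OC)c5)c4c3[C@@H]2c2cc(OC)cc(OC)c2[C@H](c2ccc(OC)cc2OC)C4)cc1 | intermediate
31 | octamethyl ether with cis outer dihydrofuran (2S,3S; methine S; 2'S,3'R) | COc1ccc([C@H]2Oc3cc4c(c5c3[C@@H]2c2cc(OC)cc(OC)c2[C@H](c2ccc(OC)cc2OC)C5)[C@@H](c2cc(OC)cc(OC)c2)[C@@H](c2ccc(OC)cc2)O4)cc1 | intermediate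
32 | octamethyl ether of the target, both dihydrofurans trans (2S,3S; methine S; 2'R,3'R) | COc1ccc([C@H]2Oc3cc4c(c5c3[C@@H]2c2cc(OC)cc(OC)c2[C@H](c2ccc(OC)cc2OC)C5)[C@@H](c2cc(OC)cc(OC)c2)[C@H](c2ccc(OC)cc2)O4)cc1 | intermediate
33 | CNP0154047.3 (2S,3S; methine S; 2'R,3'R) | Oc1ccc([C@H]2Oc3cc4c(c5c3[C@@H]2c2cc(O)cc(O)c2[C@H](c2ccc(O)cc2O)C5)[C@@H](c2cc(O)cc(O)c2)[C@H](c2ccc(O)cc2)O4)cc1 | target

Total step count: 19. Longest linear sequence: 16 steps (steps 1–3 and 7–19).

Steps most likely to fail

1. Step 10.
What may go wrong:
- Formate may hand its hydride to the arylpalladium species before the slow seven-membered insertion takes place, which amounts to a net loss of the triflate.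
- The metal may instead palladate the C6–H bond of ring D.
- The insertion may revert.
- The methine may bias the two furan faces too weakly.

The fallback uses known chemistry, sets out from 18 and comes back at 19, and separates closure from reduction. Without any hydride donor, 18 is cyclised by an intramolecular Heck-type heteroarylation of the furan C3–H bond (Pd2(dba)3, dppf, 1,2,2,6,6-pentamethylpiperidine, DMF, 110 °C). This closure is not raced by a reductant and should give the rearomatised cyclohepta-fused 2,3-diarylbenzofuran F1. Ionic hydrogenation (Et3SiH, TFA, CH2Cl2, 0 °C to rt) then protonates C3 on the face chosen by the S methine and delivers hydride to the 2-aryl oxocarbenium ion. The same acid equilibrates C2 through reversible C2–O ionisation to the trans isomer 19.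

2. Step 16.
What may go wrong:
- The condensation may stall because two ortho substituents shield the carbonyl carbon.
- Forcing it may begin to cleave the benzylic ether.
- The hindered carbene of step 17 may respond poorly to the catalyst.

The fallback sets out from 28 and comes back at 32, bypassing steps 16–18 by one-carbon homologation and cationic ring closure. Corey–Chaykovsky methylenation of 28 (Me3SI, KHMDS, THF, 0 °C) gives the 2,2-diaryloxirane F2. Meinwald rearrangement (ZnI2, CH2Cl2, rt) gives the diarylacetaldehyde F3, and addition of 4-methoxyphenylmagnesium bromide (THF, −78 °C) gives the triarylethanol F4. TFA with pentamethylbenzene as cation trap (CH2Cl2, 0 °C) removes the 4-methoxybenzyl group from the C6 oxygen and ionises the carbinol, and the freed phenol closes the trans-dihydrofuran. Since C3' is then set by the substrate alone, 32 forms together with its (2'S,3'S) diastereomer F5 and is separated from it by chromatography.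

3. Step 1.
What may go wrong:
- Insertion of the aryl–rhodium species into a coumarin whose C4 is shielded by the peri methoxy group is slow.
- The electron-rich, ortho-substituted boronic acid may be consumed by protodeboronation first.

The fallback sets out from 1 and comes back at 3. It uses a more reactive nucleophile and parts the enantiomers afterwards. Copper-catalysed conjugate addition of commercial 2,4-dimethoxyphenylmagnesium bromide (CuBr·SMe2, TMSCl, THF, −40 °C) to 1 should give the racemic lactone F6. Preparative chromatography on a chiral stationary phase (supercritical CO2/MeOH) then delivers the S enantiomer 3.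

Further compounds
F1 | step 10 | rearomatised cyclohepta-fused 2,3-diarylbenzofuran pivalate (methine S) | COc1ccc(-c2oc3cc(OC(=O)C(C)(C)C)cc4c3c2-c2cc(OC)cc(OC)c2[C@H](c2ccc(OC)cc2OC)C4)cc1
F2 | step 16 | 2,2-diaryloxirane from 28 (both epimers at the oxirane carbon) | COc1ccc([C@H]2Oc3cc(OCc5ccc(OC)cc5)c(C5(CO5)c5cc(OC)cc(OC)c5)c4c3[C@@H]2c2cc(OC)cc(OC)c2[C@H](c2ccc(OC)cc2OC)C4)cc1
F3 | step 16 | diarylacetaldehyde (both epimers at the future C3') | COc1ccc([C@H]2Oc3cc(OCc5ccc(OC)cc5)c(C(C=O)c5cc(OC)cc(OC)c5)c4c3[C@@H]2c2cc(OC)cc(OC)c2[C@H](c2ccc(OC)cc2OC)C4)cc1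
F4 | step 16 | triarylethanol (isomer mixture at the two new centres) | COc1ccc([C@H]2Oc3cc(OCc5ccc(OC)cc5)c(C(C(O)c5ccc(OC)cc5)c5cc(OC)cc(OC)c5)c4c3[C@@H]2c2cc(OC)cc(OC)c2[C@H](c2ccc(OC)cc2OC)C4)cc1
F5 | step 16 | (2'S,3'S) diastereomer of 32 | COc1ccc([C@H]2Oc3cc4c(c5c3[C@@H]2c2cc(OC)cc(OC)c2[C@H](c2ccc(OC)cc2OC)C5)[C@H](c2cc(OC)cc(OC)c2)[C@@H](c2ccc(OC)cc2)O4)cc1
F6 | step 1 | racemic 4-(2,4-dimethoxyphenyl)-5,7-dimethoxychroman-2-one | O=C1CC(c2ccc(OC)cc2OC)c2c(OC)cc(OC)cc2O1
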